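**Plan**
- Retrosynthetic cuts, in order: the silylethyl ester O–C bond, C8=C17, C12–C13, C9–C11, C2=C3 (after removing the C2 acetate and a C3 bromine handle), then C1–C10 and C4–C5.
- Enabling feature: in ring B the methyl-bearing quaternary C10 sits between C9 and C5, C5 carries the gem-dimethyl carbon C4, and C10 carries C1. This is the pattern left when 2-methylcyclohex-2-enone (carbonyl = C9, α-carbon = C10, β-carbon = C5) takes an isobutyrate nucleophile at C5 and an allyl electrophile at C10.
- Forward order: ring B is bought; one flask adds C4 (with C3) and C1–C2; ring A closes by olefin metathesis at C2=C3; the side chain is joined to C9 by two cross-couplings (C9–C11, then C12–C13); C8 is oxygenated and methylenated last.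
- Stereochemistry: C5 from the chiral boron Lewis acid; C10 from allylation anti to the C5 substituent; C2 from trans-diaxial opening of an α-bromonium ion; C9 from α-face hydroboration (also the stable epimer next to the C8 ketone); 13Z from anti hydroiodination of a but-2-ynoate, kept through the coupling.

Key step: step 1

Remark: atom labels follow labdane numbering in every intermediate; β is the face of the C10 methyl group, α the opposite face.
Assumption: the (S)-prolinol-derived boron cation is taken to deliver the ketene acetal to the enone face that gives (R) at C5, as the target requires; if the sense were opposite, the (R)-prolinol catalyst would be used.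

**Step 1**
Reactants: 1 2-methylcyclohex-2-en-1-one; 2 1-methoxy-2-methyl-1-(trimethylsilyloxy)prop-1-ene; 3 allyl bromide
Product: 6 methyl 2-methyl-2-[(1R,2S)-2-methyl-3-oxo-2-(prop-2-en-1-yl)cyclohexyl]propanoate, via enol silane 4 (not isolated), via lithium enolate 5 (not isolated)
Conditions: N-protonated (S)-1-(2-methylphenyl)-3,3-diphenyltetrahydro-1H,3H-pyrrolo[1,2-c][1,3,2]oxazaborole as its (CF3SO2)2N− salt (20 mol %, from (S)-α,α-diphenylprolinol, 2-methylphenylboronic acid and HN(SO2CF3)2), Ph3PO (25 mol %), toluene, −20 °C; then MeLi, THF, 0 °C; then 3, HMPA, −78 → 0 °C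
Reagents that add atoms: none
Why: The boron cation binds the carbonyl oxygen of 1, the ketene acetal 2 adds to the β-carbon (C5) from the enone face left open by the aryl groups, and the silyl group passes to the enolate oxygen, so the tetrasubstituted enol silane 4 forms with its double bond fixed between C9 and C10. Methyllithium attacks silicon of 4 (releasing tetramethylsilane) to give the regiodefined lithium enolate 5, which is C-allylated at C10 by 3 in an SN2 reaction. The closest known reaction types are the catalytic enantioselective Mukaiyama–Michael addition of silyl ketene acetals to cycloalkenones and the regiospecific alkylation of lithium enolates released from enol silanes. No ring is closed: the step forms C4–C5 and C1–C10 on the purchased ring-B carbocycle. C5 is set by the chiral Lewis acid, and C10 by the substrate, because the bulky C5 substituent sits pseudoaxial to avoid the C10 methyl and allyl bromide approaches the opposite face, giving the trans relation of C1 and C4 that a trans-decalin needs. The step needs C- rather than O-allylation and survival of the ester toward MeLi; the soft allyl bromide on a lithium enolate in THF/HMPA should secure the first, and the pivalate-like hindrance of the α-quaternary ester with about one equivalent of MeLi at low temperature the second.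

**Step 2**
Reactants: 6 methyl 2-methyl-2-[(1R,2S)-2-methyl-3-oxo-2-(prop-2-en-1-yl)cyclohexyl]propanoate
Product: 7 3-(1-hydroxy-2-methylpropan-2-yl)-2-methyl-2-(prop-2-en-1-yl)cyclohexan-1-ol (C5 and C10 as in 6; both C9 carbinol epimers)
Conditions: LiAlH4, THF, 0 °C → rt
Reagents that add atoms: none
Why: Lithium aluminium hydride reduction converts the hindered ester into the neopentyl-type primary alcohol and the ketone into the C9 carbinol in one operation; the C9 epimers need no separation because both are oxidised again in step 3, and C5 and C10 are untouched.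

**Step 3**
Reactants: 7 3-(1-hydroxy-2-methylpropan-2-yl)-2-methyl-2-(prop-2-en-1-yl)cyclohexan-1-ol
Product: 8 2-methyl-2-[2-methyl-3-oxo-2-(prop-2-en-1-yl)cyclohexyl]propanal (C5 and C10 as in 6)
Conditions: Dess–Martin periodinane (1,1,1-triacetoxy-1,1-dihydro-1,2-benziodoxol-3(1H)-one), NaHCO3, CH2Cl2, rt
Reagents that add atoms: none
Why: Dess–Martin oxidation under buffered, non-enolising conditions returns the C9 ketone and gives the C3 aldehyde, which has no α-hydrogen and so cannot epimerise.

**Step 4**
Reactants: 8 2-methyl-2-[2-methyl-3-oxo-2-(prop-2-en-1-yl)cyclohexyl]propanal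
Product: 9 2-methyl-3-(2-methylbut-3-en-2-yl)-2-(prop-2-en-1-yl)cyclohexan-1-one (C5 and C10 as in 6)
Conditions: Ph3PCH3Br, KN(SiMe3)2, THF, 0 °C; then 8, −78 → 0 °C
Reagents that add atoms: methyltriphenylphosphonium bromide (as its ylide), C[P+](c1ccccc1)(c1ccccc1)c1ccccc1.[Br-]
Why: Wittig methylenation should select the aldehyde because the C9 ketone is flanked by the quaternary C10 and one equivalent of ylide is used at low temperature, where carbonyl addition outruns enolisation.

**Step 5**
Reactants: 9 2-methyl-3-(2-methylbut-3-en-2-yl)-2-(prop-2-en-1-yl)cyclohexan-1-one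
Product: 10 trans-fused 5,5,8a-trimethyl-3,4,4a,5,8,8a-hexahydronaphthalen-1(2H)-one (9-oxo, C2=C3 alkene, 5α-H, 10β-CH3)
Conditions: second-generation Grubbs catalyst RuCl2(=CHPh)(PCy3)(H2IMes) (5 mol %), CH2Cl2, 40 °C
Reagents that add atoms: none
Why: Ring-closing olefin metathesis joins the C10 allyl group and the C4 vinyl group, which sit trans on neighbouring ring carbons, into the six-membered ring A with a C2=C3 bond and loss of ethylene, so the ring fusion comes out trans without a new stereocentre being made.

**Step 6**
Reactants: 10 trans-fused 5,5,8a-trimethyl-3,4,4a,5,8,8a-hexahydronaphthalen-1(2H)-one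
Product: 11 3α-bromo-2β-hydroxy ketone (6-bromo-7-hydroxy-5,5,8a-trimethyloctahydronaphthalen-1(2H)-one; Br and OH trans-diaxial, 5α-H, 10β-CH3)
Conditions: N-bromosuccinimide, THF/H2O, 0 °C, dark
Reagents that add atoms: N-bromosuccinimide, O=C1CCC(=O)N1Br; water, O
Why: Bromohydrin formation: the bromonium ion forms on the α face because the axial methyl groups on C10 and C4 screen the β face, and water opens it at C2 from the β face (Fürst–Plattner trans-diaxial opening, C3 being neopentyl), which sets the axial 2β-hydroxyl.

**Step 7**
Reactants: 11 3α-bromo-2β-hydroxy ketone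
Product: 12 2β-hydroxy ketone (7-hydroxy-5,5,8a-trimethyloctahydronaphthalen-1(2H)-one; axial 2β-OH, 5α-H, 10β-CH3)
Conditions: Bu3SnH, azobisisobutyronitrile (cat.), toluene, 80 °C
Reagents that add atoms: none
Why: Tin hydride radical chain dehalogenation removes the C3 bromine through a secondary alkyl radical without affecting the C2 carbinol or the ketone.

**Step 8**
Reactants: 12 2β-hydroxy ketone
Product: 13 2β-acetoxy ketone (7-acetoxy-5,5,8a-trimethyloctahydronaphthalen-1(2H)-one; 5α-H, 10β-CH3)
Conditions: Ac2O, 4-(dimethylamino)pyridine, pyridine, 40 °C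
Reagents that add atoms: acetic anhydride, CC(=O)OC(C)=O
Why: Nucleophile-catalysed acetylation acylates the hindered axial alcohol with retention, and the acetate then serves both as the C2 substituent of the target and as the protecting group for the rest of the route.

**Step 9**
Reactants: 13 2β-acetoxy ketone
Product: 14 C9 enol triflate (7-acetoxy-5,5,8a-trimethyl-3,4,4a,5,6,7,8,8a-octahydronaphthalen-1-yl trifluoromethanesulfonate; C8=C9 alkene, 2β-OAc, 5α-H, 10β-CH3)
Conditions: (CF3SO2)2O, 2,6-di-tert-butyl-4-methylpyridine, CH2Cl2, 0 °C → rt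
Reagents that add atoms: trifluoromethanesulfonic anhydride, O=S(=O)(OS(=O)(=O)C(F)(F)F)C(F)(F)F
Why: Enol triflate formation with triflic anhydride and a hindered pyridine base: the ketone can enolise only toward C8, so a single C8=C9 enol triflate should result, and the non-nucleophilic conditions leave the acetate intact.

**Step 10**
Reactants: 14 C9 enol triflate
Product: 15 9-vinyl diene (7-acetoxy-1-ethenyl-5,5,8a-trimethyl-3,4,4a,5,6,7,8,8a-octahydronaphthalene; 2β-OAc, 5α-H, 10β-CH3)
Conditions: CH2=CHSnBu3, Pd(PPh3)4 (5 mol %), LiCl, THF, 65 °C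
Reagents that add atoms: tributyl(vinyl)stannane, C=C[Sn](CCCC)(CCCC)CCCC
Why: Stille coupling: oxidative addition of zerovalent palladium into the enol triflate, chloride-assisted transmetalation from the vinylstannane and reductive elimination form the C9–C11 bond under neutral conditions that the acetate tolerates.

**Step 11**
Reactants: 16 but-2-ynoic acid; 17 2-(trimethylsilyl)ethanol
Product: 18 2-(trimethylsilyl)ethyl but-2-ynoate
Conditions: N,N'-dicyclohexylcarbodiimide, 4-(dimethylamino)pyridine (5 mol %), CH2Cl2, 0 °C → rt
Reagents that add atoms: none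
Why: Steglich esterification (carbodiimide activation with acyl-transfer catalysis) installs a fluoride-labile ester that can later be removed beside the C2 acetate.

**Step 12**
Reactants: 18 2-(trimethylsilyl)ethyl but-2-ynoate
Product: 19 2-(trimethylsilyl)ethyl (2Z)-3-iodobut-2-enoate
Conditions: LiI, AcOH, MeCN, 80 °C
Reagents that add atoms: lithium iodide, [Li+].[I-]
Why: Hydroiodination of the ynoate: iodide adds to the β-carbon and the resulting allenolate is protonated, a net anti addition that places iodine cis to the ester and so fixes the (Z) geometry.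

**Step 13**
Reactants: 15 9-vinyl diene; 19 2-(trimethylsilyl)ethyl (2Z)-3-iodobut-2-enoate
Product: 21 2-(trimethylsilyl)ethyl (13Z)-2β-acetoxy-17-norlabda-8,13-dien-15-oate, via alkylborane 20 (not isolated)
Conditions: 9-borabicyclo[3.3.1]nonane, THF, 0 °C → rt; then 19, PdCl2(dppf), AsPh3, Cs2CO3, DMF/H2O, rt
Reagents that add atoms: none
Why: Hydroboration with 9-borabicyclo[3.3.1]nonane takes the terminal vinyl group anti-Markovnikov (boron on C12) and leaves the hindered trisubstituted ring alkene, and the B-alkyl Suzuki–Miyaura coupling with the vinyl iodide then forms C12–C13 with retention of the alkene geometry, giving 13Z.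

**Step 14**
Reactants: 21 2-(trimethylsilyl)ethyl (13Z)-2β-acetoxy-17-norlabda-8,13-dien-15-oate
Product: 22 2-(trimethylsilyl)ethyl (13Z)-2β-acetoxy-8α-hydroxy-17-norlabd-13-en-15-oate (9α-H)
Conditions: BH3·THF, THF, 0 °C → rt; then NaBO3·4H2O, THF/H2O, rt
Reagents that add atoms: sodium perborate (hydrate water omitted), [Na+].[Na+].O[B-]1(O)OO[B-](O)(O)OO1
Why: Brown hydroboration–oxidation: electrophilic borane should add to the electron-rich C8=C9 bond in preference to the electron-poor β,β-disubstituted enoate, boron going to the less substituted C8 and hydrogen to C9 in a syn addition on the α face (anti to the axial C10 methyl), which sets 9α-H, and perborate oxidation replaces boron by hydroxyl with retention.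

**Step 15**
Reactants: 22 2-(trimethylsilyl)ethyl (13Z)-2β-acetoxy-8α-hydroxy-17-norlabd-13-en-15-oate
Product: 23 2-(trimethylsilyl)ethyl (13Z)-2β-acetoxy-8-oxo-17-norlabd-13-en-15-oate (9α-H)
Conditions: Dess–Martin periodinane, NaHCO3, CH2Cl2, rt
Reagents that add atoms: none
Why: Dess–Martin oxidation of the secondary C8 alcohol gives the ketone under buffered conditions, and the 9α-H epimer with its equatorial side chain is also the thermodynamically preferred one next to the new carbonyl, so enolisation would not erode C9.

**Step 16**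
Reactants: 23 2-(trimethylsilyl)ethyl (13Z)-2β-acetoxy-8-oxo-17-norlabd-13-en-15-oate
Product: 24 2-(trimethylsilyl)ethyl (13Z)-2β-acetoxylabda-8(17),13-dien-15-oate
Conditions: Zn, CH2Br2, TiCl4, THF, 0 °C (reagent pre-formed); then 23, CH2Cl2, rt
Reagents that add atoms: dibromomethane, BrCBr
Why: Takai–Lombardo methylenation: the zinc/titanium methylene reagent olefinates ketones but not esters and is not basic, so the acetate, the enoate and the epimerisable C9 centre should be left alone.

**Step 17**
Reactants: 24 2-(trimethylsilyl)ethyl (13Z)-2β-acetoxylabda-8(17),13-dien-15-oate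
Product: 25 (2R,5S,9S,10S,13Z)-2-acetoxylabda-8(17),13-dien-15-oic acid
Conditions: Bu4NF, THF, 0 °C → rt; dilute aq. HCl work-up
Reagents that add atoms: none
Why: Fluoride attacks silicon and the 2-(trimethylsilyl)ethyl ester fragments by β-elimination to ethylene, Me3SiF and the carboxylate, a deprotection that needs no acyl substitution and should therefore spare the hindered C2 acetate and both alkenes.

**Compound list**
1 | 2-methylcyclohex-2-en-1-one | CC1=CCCCC1=O | starting material
2 | 1-methoxy-2-methyl-1-(trimethylsilyloxy)prop-1-ene | COC(=C(C)C)O[Si](C)(C)C | starting material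
3 | allyl bromide (3-bromoprop-1-ene) | C=CCBr | starting material
4 | methyl 2-methyl-2-[(1R)-2-methyl-3-(trimethylsilyloxy)cyclohex-2-en-1-yl]propanoate (enol silane) | COC(=O)C(C)(C)[C@@H]1CCCC(O[Si](C)(C)C)=C1C | intermediate (not isolated)
5 | lithium enolate of methyl 2-methyl-2-[(1R)-2-methyl-3-oxocyclohexyl]propanoate (C9–C10 enolate) | COC(=O)C(C)(C)[C@@H]1CCCC(O[Li])=C1C | intermediate (not isolated)
6 | methyl 2-methyl-2-[(1R,2S)-2-methyl-3-oxo-2-(prop-2-en-1-yl)cyclohexyl]propanoate | O=C1CCC[C@@H](C(C)(C)C(=O)OC)[C@]1(C)CC=C | intermediate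
7 | 3-(1-hydroxy-2-methylpropan-2-yl)-2-methyl-2-(prop-2-en-1-yl)cyclohexan-1-ol (C5, C10 as in 6; C9 epimers) | OC1CCC[C@@H](C(C)(C)CO)[C@]1(C)CC=C | intermediate
8 | 2-methyl-2-[2-methyl-3-oxo-2-(prop-2-en-1-yl)cyclohexyl]propanal (C5, C10 as in 6) | O=C1CCC[C@@H](C(C)(C)C=O)[C@]1(C)CC=C | intermediate
9 | 2-methyl-3-(2-methylbut-3-en-2-yl)-2-(prop-2-en-1-yl)cyclohexan-1-one (C5, C10 as in 6) | O=C1CCC[C@@H](C(C)(C)C=C)[C@]1(C)CC=C | intermediate
10 | trans-fused 5,5,8a-trimethyl-3,4,4a,5,8,8a-hexahydronaphthalen-1(2H)-one (5α-H, 10β-CH3) | O=C1CCC[C@H]2C(C)(C)C=CC[C@]12C | intermediate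
11 | 3α-bromo-2β-hydroxy ketone (6-bromo-7-hydroxy-5,5,8a-trimethyloctahydronaphthalen-1(2H)-one) | O=C1CCC[C@H]2C(C)(C)[C@H](Br)[C@@H](O)C[C@]12C | intermediate
12 | 2β-hydroxy ketone (7-hydroxy-5,5,8a-trimethyloctahydronaphthalen-1(2H)-one) | O=C1CCC[C@H]2C(C)(C)C[C@@H](O)C[C@]12C | intermediate
13 | 2β-acetoxy ketone (7-acetoxy-5,5,8a-trimethyloctahydronaphthalen-1(2H)-one) | O=C1CCC[C@H]2C(C)(C)C[C@@H](OC(C)=O)C[C@]12C | intermediate
14 | C9 enol triflate (7-acetoxy-5,5,8a-trimethyl-3,4,4a,5,6,7,8,8a-octahydronaphthalen-1-yl trifluoromethanesulfonate) | O=S(=O)(OC1=CCC[C@H]2C(C)(C)C[C@@H](OC(C)=O)C[C@]12C)C(F)(F)F | intermediate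
15 | 9-vinyl diene (7-acetoxy-1-ethenyl-5,5,8a-trimethyl-3,4,4a,5,6,7,8,8a-octahydronaphthalene) | C=CC1=CCC[C@H]2C(C)(C)C[C@@H](OC(C)=O)C[C@]12C | intermediate
16 | but-2-ynoic acid | CC#CC(=O)O | starting material
17 | 2-(trimethylsilyl)ethanol | C[Si](C)(C)CCO | starting material
18 | 2-(trimethylsilyl)ethyl but-2-ynoate | CC#CC(=O)OCC[Si](C)(C)C | intermediate
19 | 2-(trimethylsilyl)ethyl (2Z)-3-iodobut-2-enoate | C/C(I)=C/C(=O)OCC[Si](C)(C)C | intermediate
20 | B-alkyl-9-borabicyclo[3.3.1]nonane from 15 (boron on C12) | C(CB1C2CCCC1CCC2)C1=CCC[C@H]2C(C)(C)C[C@@H](OC(C)=O)C[C@]12C | intermediate (not isolated)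
21 | 2-(trimethylsilyl)ethyl (13Z)-2β-acetoxy-17-norlabda-8,13-dien-15-oate | C[Si](C)(C)CCOC(=O)/C=C(C)\CCC1=CCC[C@H]2C(C)(C)C[C@@H](OC(C)=O)C[C@]12C | intermediate
22 | 2-(trimethylsilyl)ethyl (13Z)-2β-acetoxy-8α-hydroxy-17-norlabd-13-en-15-oate (9α-H) | O[C@@H]1CC[C@H]2C(C)(C)C[C@@H](OC(C)=O)C[C@]2(C)[C@H]1CC/C(C)=C\C(=O)OCC[Si](C)(C)C | intermediate
23 | 2-(trimethylsilyl)ethyl (13Z)-2β-acetoxy-8-oxo-17-norlabd-13-en-15-oate (9α-H) | O=C1CC[C@H]2C(C)(C)C[C@@H](OC(C)=O)C[C@]2(C)[C@H]1CC/C(C)=C\C(=O)OCC[Si](C)(C)C | intermediate
24 | 2-(trimethylsilyl)ethyl (13Z)-2β-acetoxylabda-8(17),13-dien-15-oate | C=C1CC[C@H]2C(C)(C)C[C@@H](OC(C)=O)C[C@]2(C)[C@H]1CC/C(C)=C\C(=O)OCC[Si](C)(C)C | intermediate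
25 | (2R,5S,9S,10S,13Z)-2-acetoxylabda-8(17),13-dien-15-oic acid | C=C1CC[C@H]2C(C)(C)C[C@@H](OC(C)=O)C[C@]2(C)[C@H]1CC/C(C)=C\C(=O)O | target

**Step count**
Total: 17 steps. Longest linear sequence: 15 steps (steps 1–10 and 13–17, from 2-methylcyclohex-2-en-1-one); the side-chain piece takes 2 steps (11 and 12).

**Steps most likely to fail**

Step 1. Methyllithium may add to the ester or be consumed by acidic catalyst residues, so that the enol silane is only partly unmasked. The allylation may also lose its anti preference or go to oxygen. The fallback sets out from enol silane 4, isolated after the Michael stage by filtration through basic alumina and evaporation, and replaces the lithium enolate alkylation by a palladium-catalysed Tsuji allylation: allyl methyl carbonate, Pd2(dba)3, 1,2-bis(diphenylphosphino)ethane and catalytic Bu4N[Ph3SiF2] in THF at rt. The π-allyl palladium electrophile is attacked by the enolate released in situ, again anti to the C5 substituent. The fallback comes back to the route at compound 6 and makes no new compound.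

Step 14. Borane may also hydroborate or reduce the conjugated enoate, or add only sluggishly to the hindered ring alkene. The fallback sets out from 21 and oxygenates C8 without any hydride reagent. Epoxidation with 3-chloroperoxybenzoic acid (NaHCO3, CH2Cl2, 0 °C) should touch only the electron-rich C8=C9 bond, from the α face, to give 2-(trimethylsilyl)ethyl (13Z)-2β-acetoxy-8α,9α-epoxy-17-norlabd-13-en-15-oate F1. BF3·OEt2 in CH2Cl2 at −78 °C then triggers a Meinwald rearrangement with hydride shift from C8 to C9, giving the 8-ketone. Brief treatment with DBU equilibrates C9, now α to the carbonyl, to the equatorial side chain. The fallback comes back to the route at compound 23.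

Step 6. The bromonium ion may form on the wrong face, or water may open it at C3 rather than at C2, because attack at C2 from the β face has to pass two syn-axial methyl groups. Either would give regio- or stereoisomeric bromohydrins. The fallback sets out from 10 and sets C2 by carbonyl reduction instead of bromonium opening. BH3·THF followed by NaOH/H2O2 hydroborates the C2=C3 bond with boron on C2 (away from neopentyl C3) and reduces the ketone, giving the 2α,9-diol (7-hydroxy analogue of the decalin-1-ol, C9 epimers) F2. Dess–Martin oxidation gives the 2,9-dione (5,5,8a-trimethylhexahydronaphthalene-1,7-dione) F3. One equivalent of LiBH(s-Bu)3 in THF at −78 °C should then reduce the C2 carbonyl, which has no α-substituents, ahead of the C9 carbonyl shielded by the quaternary C10. Hydride arrives from the α face, opposite the two axial methyl groups, so the axial 2β-alcohol results. The fallback comes back to the route at compound 12.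

**Further compounds**
F0 | step 1 | none | none
F1 | step 14 | 2-(trimethylsilyl)ethyl (13Z)-2β-acetoxy-8α,9α-epoxy-17-norlabd-13-en-15-oate | O1[C@@H]2CC[C@H]3C(C)(C)C[C@@H](OC(C)=O)C[C@]3(C)[C@]12CC/C(C)=C\C(=O)OCC[Si](C)(C)C
F2 | step 6 | 2α,9-diol: trans-fused 5,5,8a-trimethyldecahydronaphthalene-1,7-diol (2α-OH, C9 epimers, 5α-H, 10β-CH3) | OC1CCC[C@H]2C(C)(C)C[C@H](O)C[C@]12C
F3 | step 6 | 2,9-dione: trans-fused 5,5,8a-trimethylhexahydronaphthalene-1,7(2H,8H)-dione (5α-H, 10β-CH3) | O=C1CCC[C@H]2C(C)(C)CC(=O)C[C@]12C
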